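Ring C (O1–C2–C3–C4–C4a–C8a) is cut at C3–C4. This unfolds the flavanone into an achiral salicylaldehyde whose O1 carries a 1-arylvinyl group. One Rh-catalysed enantioselective intramolecular hydroacylation adds the formyl C–H across the C2=C3 enol ether. It closes ring C, creates the C4 ketone and sets C2 as S, with no atom lost. The step exploits the C5–OH···O=C4 hydrogen bond, which turns the formyl C–H towards O1, and the 1,1-disubstituted, non-isomerisable O1–C2(=C3H2)–aryl unit. The precursor comes from 3-geranylphloroglucinaldehyde by double etherification and elimination. The second enol ether, on O7, serves as protecting group.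

Key step: step 5

Assumption: no close analogue predicts the sense of induction of the ligand, so the route is written for the enantiomer of DTBM-SEGPHOS that gives hydride delivery to the Re face of C2; both antipodes are commercial.

Step 1
Reactants: 1 2,4,6-trihydroxybenzaldehyde; 2 geranyl bromide, (2E)-1-bromo-3,7-dimethylocta-2,6-diene
Product: 3 3-geranyl-2,4,6-trihydroxybenzaldehyde (geranyl = (2E)-3,7-dimethylocta-2,6-dien-1-yl)
Conditions: KOH (1.0 equiv), MeOH, 0 °C to rt, slight excess of 1
Reagents that add atoms: none
Why: Phenolate C-alkylation by SN2 at the primary allylic bromide keeps the E-alkene and the linear geranyl connectivity, because in the protic medium the solvated phenolate oxygens are shielded and ring carbon C3 (equivalent to C5 by symmetry) attacks, while the excess of 1 should limit a second alkylation.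

Step 2
Reactants: 4 4-(methoxymethoxy)benzaldehyde
Product: 5 rac-2-chloro-1-[4-(methoxymethoxy)phenyl]ethanol
Conditions: ClCH2I, MeLi·LiBr (added last, slowly), THF, −78 °C; AcOH quench at −78 °C
Reagents that add atoms: chloroiodomethane, ClCI
Why: In this carbenoid addition, fast Li/I exchange makes chloromethyllithium in the presence of the aldehyde, which traps it at once, and the cold acidic quench protonates the alkoxide before it can close to the epoxide; the carbinol centre is racemic, which does not matter because step 4 flattens it.

Step 3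
Reactants: 3 3-geranyl-2,4,6-trihydroxybenzaldehyde; 5 rac-2-chloro-1-[4-(methoxymethoxy)phenyl]ethanol (2.2 equiv)
Product: 6 4,6-bis{2-chloro-1-[4-(methoxymethoxy)phenyl]ethoxy}-3-geranyl-2-hydroxybenzaldehyde (mixture of diastereomers at the two ether carbons)
Conditions: PPh3, DIAD (2.4 equiv each), THF, 0 °C to rt
Reagents that add atoms: none
Why: This twofold Mitsunobu etherification follows the intrinsic order of the three phenols, with 4-OH (para to CHO, most acidic, not chelated) reacting before 6-OH (flanked by H), while 2-OH stays free because it is hydrogen-bonded to the formyl group and wedged between it and the geranyl chain; both new ether centres form without control and are erased in step 4.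

Step 4
Reactants: 6 bis(2-chloro ether)
Product: 7 3-geranyl-2-hydroxy-4,6-bis({1-[4-(methoxymethoxy)phenyl]ethenyl}oxy)benzaldehyde
Conditions: KOtBu (3.5 equiv), THF, 0 °C to rt; pH 7 buffer work-up
Reagents that add atoms: none
Why: Twofold E2 dehydrochlorination is the standard route from 2-haloethyl aryl ethers to aryl vinyl ethers and is helped here by the benzylic α-oxy C–H; the first equivalent of base turns 2-OH into the phenoxide, which shields the non-enolisable aldehyde, and THF instead of DMSO should keep the geranyl alkene out of conjugation.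

Step 5
Reactants: 7 bis(enol ether) salicylaldehyde
Product: 8 (2S)-6-geranyl-5-hydroxy-2-[4-(methoxymethoxy)phenyl]-7-({1-[4-(methoxymethoxy)phenyl]ethenyl}oxy)chroman-4-one
Conditions: [Rh(cod)Cl]2 (2.5 mol %), DTBM-SEGPHOS (5.5 mol %; ligand enantiomer chosen for (2S)-8), NaBArF4 (6 mol %), 4 Å MS, THF (0.05 M), 60 °C, no base
Reagents that add atoms: none
Why: Proposed new method: the cationic Rh(I)–bisphosphine binds the C2=C3 enol ether (flavanone numbering; C5–OH is the 2-OH of 7), inserts into the neighbouring formyl C–H by oxidative addition, transfers the hydride to C2 by migratory insertion so that Rh ends on the primary C3 in a seven-membered acyl–alkyl rhodacycle, and forms C3–C4 by reductive elimination. The closest known reaction type is the Rh-catalysed enantioselective intramolecular hydroacylation of ortho-(2-substituted allyl)benzaldehydes to 3-substituted 1-tetralones, of which 7 is the O1-for-CH2 analogue, but an aryl 1-arylvinyl ether has not been shown as acceptor. Ring C closes in a formal 6-endo-trig mode. The only new stereocentre, C2, is under catalyst control: the C2-symmetric ligand differentiates the enantiotopic alkene faces so that hydride reaches the Re face of C2, which gives S. The step needs regioselectivity (H to C2, not the 5-exo path to a 2-aryl-2-methylbenzofuran-3-one), secured by the reluctance of Rh to carry a tertiary alkyl and to build a quaternary centre, and it needs cyclisation to outrun decarbonylation, which the C5–OH···O=C hydrogen bond supports by holding the formyl C–H next to the bound alkene, while base-free conditions keep the phenol from trapping Rh as a phenoxide chelate on the wrong side of C4. The enol ether has no allylic hydrogen and cannot isomerise, and the O7 enol ether (para to the formyl group) and the trisubstituted geranyl alkenes cannot reach the acyl–Rh centre intramolecularly.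

Step 6
Reactants: 8 protected flavanone
Product: 9 bonannione A, (2S)-6-geranyl-5,7-dihydroxy-2-(4-hydroxyphenyl)chroman-4-one
Conditions: 3 M aq HCl–MeOH (1:10), 45 °C
Reagents that add atoms: none
Why: Acid-catalysed acetal exchange removes both MOM groups, and C-protonation of the O7 enol ether followed by hydrolysis of the hemiketal frees 7-OH, while C2 is safe because flavanones racemise through base-induced ring opening and the mild temperature should spare the geranyl chain.

Compound list
1 | 2,4,6-trihydroxybenzaldehyde | O=Cc1c(O)cc(O)cc1O | starting material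
2 | geranyl bromide | CC(C)=CCC/C(C)=C/CBr | starting material
3 | 3-geranyl-2,4,6-trihydroxybenzaldehyde | CC(C)=CCC/C(C)=C/Cc1c(O)cc(O)c(C=O)c1O | intermediate
4 | 4-(methoxymethoxy)benzaldehyde | COCOc1ccc(C=O)cc1 | starting material
5 | rac-2-chloro-1-[4-(methoxymethoxy)phenyl]ethanol | COCOc1ccc(C(O)CCl)cc1 | intermediate
6 | 4,6-bis{2-chloro-1-[4-(methoxymethoxy)phenyl]ethoxy}-3-geranyl-2-hydroxybenzaldehyde (diastereomer mixture) | CC(C)=CCC/C(C)=C/Cc1c(OC(CCl)c2ccc(OCOC)cc2)cc(OC(CCl)c2ccc(OCOC)cc2)c(C=O)c1O | intermediate
7 | 3-geranyl-2-hydroxy-4,6-bis({1-[4-(methoxymethoxy)phenyl]ethenyl}oxy)benzaldehyde | CC(C)=CCC/C(C)=C/Cc1c(OC(=C)c2ccc(OCOC)cc2)cc(OC(=C)c2ccc(OCOC)cc2)c(C=O)c1O | intermediate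
8 | (2S)-6-geranyl-5-hydroxy-2-[4-(methoxymethoxy)phenyl]-7-({1-[4-(methoxymethoxy)phenyl]ethenyl}oxy)chroman-4-one | CC(C)=CCC/C(C)=C/Cc1c(OC(=C)c2ccc(OCOC)cc2)cc2c(c1O)C(=O)C[C@@H](c1ccc(OCOC)cc1)O2 | intermediate
9 | bonannione A | CC(C)=CCC/C(C)=C/Cc1c(O)cc2c(c1O)C(=O)C[C@@H](c1ccc(O)cc1)O2 | target

Total step count: 6. Longest linear sequence: 5 steps (1, 3, 4, 5, 6).

Steps most likely to fail

Step 5 (proposed new method). The acyl rhodium hydride may decarbonylate before insertion. The alkyl rhodium intermediate may undergo β-aryloxy elimination. Insertion may take the opposite regiochemistry, or facial selectivity may be poor. The fallback uses known chemistry, sets out from 3 and 5, and comes back at 9. It sets the stereocentre before ring closure and closes the same bond by carbene umpolung.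
- Mono-protection of 3 at the most acidic 4-OH (MOMCl, 1 equiv, i-Pr2NEt, CH2Cl2, 0 °C) gives 3-geranyl-2,6-dihydroxy-4-(methoxymethoxy)benzaldehyde F1.
- Racemic 5 is oxidised with Dess–Martin periodinane to 2-chloro-1-[4-(methoxymethoxy)phenyl]ethanone F2.
- Noyori asymmetric transfer hydrogenation of F2 (RuCl[(R,R)-TsDPEN](p-cymene), HCO2H/Et3N) gives (S)-2-chloro-1-[4-(methoxymethoxy)phenyl]ethanol F3.
- Mitsunobu etherification of F1 with F3 at the less hindered 6-OH, with inversion, gives 6-{(1R)-2-chloro-1-[4-(methoxymethoxy)phenyl]ethoxy}-3-geranyl-2-hydroxy-4-(methoxymethoxy)benzaldehyde F4, which already holds the spatial arrangement of C2.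
- An NHC-catalysed intramolecular nucleophilic substitution follows (triazolium precatalyst, i-Pr2NEt, catalytic NaI, toluene, 80 °C). This is the known closure of 2-(2-haloethoxy)benzaldehydes to chroman-4-ones through the Breslow intermediate. It forms C3–C4 without touching C2 and gives (2S)-6-geranyl-5-hydroxy-7-(methoxymethoxy)-2-[4-(methoxymethoxy)phenyl]chroman-4-one F5.
- The conditions of step 6 then give 9.

Step 3. The p-alkoxybenzylic oxyphosphonium ion may ionise and then lose a proton or C-alkylate ring A. The second etherification may stay incomplete, or site selectivity between 6-OH and 2-OH may be lost. The fallback sets out from 3 and 4 and comes back at 7. It replaces the redox condensation by SN alkylation.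
- Wittig methylenation of 4 (Ph3P=CH2, THF) gives 1-(methoxymethoxy)-4-vinylbenzene F6.
- Bromine addition (Br2, CH2Cl2, −78 °C) gives 1-(1,2-dibromoethyl)-4-(methoxymethoxy)benzene F7.
- The benzylic bromide of F7 alkylates the 4- and 6-phenolates of 3 (K2CO3, DMF, 0 °C to rt). This gives 4,6-bis{2-bromo-1-[4-(methoxymethoxy)phenyl]ethoxy}-3-geranyl-2-hydroxybenzaldehyde F8.
- KOtBu as in step 4 eliminates the better leaving group and gives 7.

Step 1. The ambident phenolate may undergo O-alkylation, a second alkylation, or dearomatising geminal alkylation. The fallback sets out from 2 and comes back at 3. It inverts the order of the two C–C bond formations.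
- Commercial phloroglucinol is cheap and threefold symmetric and can be used in large excess. It is C-alkylated with 2 (aq KOH, 0 °C to rt) to 2-geranylphloroglucinol F9.
- Vilsmeier–Haack formylation (POCl3, DMF, EtOAc, 0 °C; aq NaOAc) at one of the two equivalent free ring positions gives 3.

Further compounds
F1 | step 5 | 3-geranyl-2,6-dihydroxy-4-(methoxymethoxy)benzaldehyde | CC(C)=CCC/C(C)=C/Cc1c(OCOC)cc(O)c(C=O)c1O
F2 | step 5 | 2-chloro-1-[4-(methoxymethoxy)phenyl]ethanone | COCOc1ccc(C(=O)CCl)cc1
F3 | step 5 | (S)-2-chloro-1-[4-(methoxymethoxy)phenyl]ethanol | COCOc1ccc([C@H](O)CCl)cc1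
F4 | step 5 | 6-{(1R)-2-chloro-1-[4-(methoxymethoxy)phenyl]ethoxy}-3-geranyl-2-hydroxy-4-(methoxymethoxy)benzaldehyde | CC(C)=CCC/C(C)=C/Cc1c(OCOC)cc(O[C@@H](CCl)c2ccc(OCOC)cc2)c(C=O)c1O
F5 | step 5 | (2S)-6-geranyl-5-hydroxy-7-(methoxymethoxy)-2-[4-(methoxymethoxy)phenyl]chroman-4-one | CC(C)=CCC/C(C)=C/Cc1c(OCOC)cc2c(c1O)C(=O)C[C@@H](c1ccc(OCOC)cc1)O2
F6 | step 3 | 1-(methoxymethoxy)-4-vinylbenzene | C=Cc1ccc(OCOC)cc1
F7 | step 3 | 1-(1,2-dibromoethyl)-4-(methoxymethoxy)benzene | BrCC(Br)c1ccc(OCOC)cc1
F8 | step 3 | 4,6-bis{2-bromo-1-[4-(methoxymethoxy)phenyl]ethoxy}-3-geranyl-2-hydroxybenzaldehyde | CC(C)=CCC/C(C)=C/Cc1c(OC(CBr)c2ccc(OCOC)cc2)cc(OC(CBr)c2ccc(OCOC)cc2)c(C=O)c1O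
F9 | step 1 | 2-geranylphloroglucinol | CC(C)=CCC/C(C)=C/Cc1c(O)cc(O)cc1O
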